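A direct plan would close ring C last, by an aryne annulation: the o-silylaryl triflate A1 (ring A with the prenyl group and two MOM ethers) would release aryne A2 with fluoride, the sodium alkoxide of the (S)-β-hydroxynitrile A3 would add through oxygen, the aryl anion would close onto the nitrile, and hydrolysis would give the tris-MOM flavanone A4, to be deprotected with aqueous HCl.
Weak point 1, the preparation of A1: five linear steps (bis-protection, lithiation–prenylation, C–H borylation–oxidation, bromination, silyl migration–triflation) would only decorate a benzene ring and build no bond of the core.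
Weak point 2, the annulation of A2 with A3 to A4: it would have no close precedent for an aliphatic alkoxide with a nitrile trap. The aryl anion would sit within reach of the acidic CH2CN protons, so proton transfer and β-elimination of the new aryl ether would compete with ring closure, and the regiochemistry would rest on one OMOM group.
Weak point 3, the final triple MOM cleavage in warm aqueous HCl: a prenyl group flanked by two freed phenols would be exposed to acid-catalysed cyclisation to a dimethylchroman and to hydration.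

**Retrosynthetic overview**
- The C2–C1' bond is cut last: a rhodium-catalysed asymmetric 1,4-addition of an arylboronic acid to a chromone would attach ring B and set C2 under catalyst control.
- Ring A of that chromone (C4a, C5, C6, C7, C8, C8a) would be built from open-chain parts on a bought pyranone (ring C): a Danheiser benzannulation of a pyranone diazoketone with a prenyl siloxyalkyne forms C5–C6, C7–C8 and C4a–C5.
- Ring order: ring C first (comanic acid), ring A second, ring B attached last.
- The polarity of the ynol ether puts the prenyl group on C6, between the C5 hydroxyl (born free from the ketene carbonyl, peri to C4=O) and the C7 oxygen (born as its silyl ether). No arene decoration, no aryne and no acid near the prenyl group are needed.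

Key step: step 3

Assumption: comanic acid, ethyl 4-methylpent-3-enoate and 4-bromo-2-methoxyphenol are taken as catalogue compounds; the (S)-bisphosphine (S)-MeO-F12-BIPHEP, (S)-2,2'-bis[bis(3,4,5-trifluorophenyl)phosphino]-6,6'-dimethoxy-1,1'-biphenyl, is taken to give (2S) as (S)-BINAP gives (S)-3-arylcyclohexanones, and the (R)-ligand would be used if a first run showed the opposite sense.

Step 1
Reactants: 1 comanic acid (4-oxo-4H-pyran-2-carboxylic acid)
Product: 3 2-(2-diazoacetyl)-4H-pyran-4-one, via acid chloride 2 (not isolated)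
Conditions: SOCl2 (neat), 70 °C, then evaporation; CH2N2 (3 equiv), Et2O/CH2Cl2, −10 °C
Reagents that add atoms: thionyl chloride, O=S(Cl)Cl; diazomethane, C=[N+]=[N-]
Why: Acylation of diazomethane by the acid chloride (first stage of the Arndt–Eistert sequence) should be much faster at low temperature than dipolar addition to the pyranone C=C bonds, and the excess diazomethane scavenges HCl.

Step 2
Reactants: 4 ethyl 4-methylpent-3-enoate
Product: 7 triisopropyl[(5-methylhex-4-en-1-yn-1-yl)oxy]silane, via dibromo enolate 5 (not isolated), via lithium ynolate 6 (not isolated)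
Conditions: 4, CH2Br2, THF, −78 °C, addition of lithium 2,2,6,6-tetramethylpiperidide; LiN(SiMe3)2; n-BuLi, −78 °C to rt; i-Pr3SiCl, −78 to 0 °C
Reagents that add atoms: dibromomethane, BrCBr; chlorotriisopropylsilane, CC(C)[Si](Cl)(C(C)C)C(C)C
Why: Kowalski ester homologation: addition of LiCHBr2 to the ester, bromine–lithium exchange on the dibromo enolate and carbenoid 1,2-shift of the prenyl group should give the ynolate, which bulky silyl chlorides trap on oxygen to give the stable triisopropylsilyl ynol ether.

Step 3
Reactants: 3 2-(2-diazoacetyl)-4H-pyran-4-one; 7 triisopropyl[(5-methylhex-4-en-1-yn-1-yl)oxy]silane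
Product: 12 5-hydroxy-6-(3-methylbut-2-en-1-yl)-7-[(triisopropylsilyl)oxy]-4H-chromen-4-one, via pyranonylketene 8 (not isolated), via cyclobutenone 9 (not isolated), via dienylketene 10 (not isolated), via dienone tautomer 11 (not isolated)
Conditions: 3 (1 equiv), 7 (1.3 equiv), ClCH2CH2Cl, hν (365 nm), rt; then 80 °C
Reagents that add atoms: none
Why: Danheiser benzannulation in its diazoketone form: light should trigger the Wolff rearrangement of 3 to pyranonylketene 8, whose carbonyl carbon is attacked by the nucleophilic, prenyl-bearing carbon of siloxyalkyne 7 in a regioselective [2+2] cycloaddition to give cyclobutenone 9. Four-electron electrocyclic opening of 9 on heating should give dienylketene 10, and six-electron electrocyclic closure of the ketene carbon onto C3 of the pyranone then forms ring A as dienone 11, which tautomerises to phenol 12. The closest known reaction type is this benzannulation of alkenyl and heteroaryl diazomethyl ketones with siloxyalkynes to resorcinol monosilyl ethers. Ring A closes by 6π electrocyclisation (C4a–C5 bond) after the intermolecular C5–C6 and C7–C8 bonds, and no stereocenter is formed. The step needs one regiochemistry only, fixed by the polarity of the ynol ether: the prenyl group lands on C6 between the free C5 hydroxyl (the former ketene carbonyl, hydrogen-bonded to C4=O) and the C7 silyl ether, and the closure site is unambiguous because the ketene-bearing pyranone carbon has a single carbon neighbour. Irradiation at 365 nm, beyond the absorption of the pyranone, should spare that chromophore, and the trisubstituted prenyl alkene should react with the ketene much more slowly than the ynol ether.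

Step 4
Reactants: 13 4-bromo-2-methoxyphenol
Product: 14 (4-bromo-2-methoxyphenoxy)triisopropylsilane
Conditions: i-Pr3SiCl, imidazole, DMF, rt
Reagents that add atoms: chlorotriisopropylsilane, CC(C)[Si](Cl)(C(C)C)C(C)C
Why: Imidazole-promoted O-silylation of the phenol, which masks the acidic OH for the lithiation and for the rhodium step.

Step 5
Reactants: 14 (4-bromo-2-methoxyphenoxy)triisopropylsilane
Product: 16 {3-methoxy-4-[(triisopropylsilyl)oxy]phenyl}boronic acid, via aryllithium 15 (not isolated)
Conditions: n-BuLi, THF, −78 °C; B(Oi-Pr)3, −78 °C to rt; 1 M aq. HCl, 0 °C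
Reagents that add atoms: triisopropyl borate, CC(C)OB(OC(C)C)OC(C)C; water, O
Why: Bromine–lithium exchange, borylation of the aryllithium and hydrolysis of the borate; the silyl ether is para to the lithiated carbon, so no silyl migration is possible.

Step 6
Reactants: 12 5-hydroxy-6-(3-methylbut-2-en-1-yl)-7-[(triisopropylsilyl)oxy]-4H-chromen-4-one; 16 {3-methoxy-4-[(triisopropylsilyl)oxy]phenyl}boronic acid
Product: 17 (2S)-5-hydroxy-2-{3-methoxy-4-[(triisopropylsilyl)oxy]phenyl}-6-(3-methylbut-2-en-1-yl)-7-[(triisopropylsilyl)oxy]-2,3-dihydro-4H-chromen-4-one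
Conditions: [Rh(OH)(cod)]2 (2.5 mol %), (S)-MeO-F12-BIPHEP (6 mol %), 16 (3 equiv), toluene/H2O, 40 °C
Reagents that add atoms: none
Why: Hayashi–Miyaura asymmetric 1,4-addition of an arylboronic acid to a chromone: the aryl–rhodium complex of the chiral bisphosphine should insert the C2=C3 bond from one face and so set C2 as (S) under catalyst control. Base-free conditions and the electron-poor ligand should suppress ring opening of the flavanone to the chalcone and 1,2-addition, and the prenyl alkene is inert to aryl–rhodium species.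

Step 7
Reactants: 17 (2S)-5-hydroxy-2-{3-methoxy-4-[(triisopropylsilyl)oxy]phenyl}-6-(3-methylbut-2-en-1-yl)-7-[(triisopropylsilyl)oxy]-2,3-dihydro-4H-chromen-4-one
Product: 18 (2S)-5,7-dihydroxy-2-(4-hydroxy-3-methoxyphenyl)-6-(3-methylbut-2-en-1-yl)-2,3-dihydro-4H-chromen-4-one
Conditions: Bu4NF (2.4 equiv), AcOH (2.6 equiv), THF, 0 °C
Reagents that add atoms: none
Why: Fluoride cleavage of both aryl silyl ethers; the acetic acid buffer keeps the freed phenols protonated, so base-induced ring opening (retro-oxa-Michael or quinone methide) that would racemise C2 should not occur, and no strong acid is present that could cyclise the prenyl group onto a flanking phenol.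

**Compound list**
1 | comanic acid (4-oxo-4H-pyran-2-carboxylic acid) | O=C(O)c1cc(=O)cco1 | starting material
2 | 4-oxo-4H-pyran-2-carbonyl chloride | O=C(Cl)c1cc(=O)cco1 | intermediate
3 | 2-(2-diazoacetyl)-4H-pyran-4-one | [N-]=[N+]=CC(=O)c1cc(=O)cco1 | intermediate
4 | ethyl 4-methylpent-3-enoate | CCOC(=O)CC=C(C)C | starting material
5 | lithium 1,1-dibromo-5-methylhexa-1,4-dien-2-olate | [Li+].[O-]C(CC=C(C)C)=C(Br)Br | intermediate
6 | lithium 5-methylhex-4-en-1-yn-1-olate | [Li+].[O-]C#CCC=C(C)C | intermediate
7 | triisopropyl[(5-methylhex-4-en-1-yn-1-yl)oxy]silane | CC(C)=CCC#CO[Si](C(C)C)(C(C)C)C(C)C | intermediate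
8 | 2-(2-oxoethenyl)-4H-pyran-4-one (pyranonylketene) | O=C=Cc1cc(=O)cco1 | intermediate
9 | 2-(3-methylbut-2-en-1-yl)-4-(4-oxo-4H-pyran-2-yl)-3-[(triisopropylsilyl)oxy]cyclobut-2-en-1-one | CC(C)=CCC1=C(O[Si](C(C)C)(C(C)C)C(C)C)C(c2cc(=O)cco2)C1=O | intermediate
10 | (3E)-2-(3-methylbut-2-en-1-yl)-4-(4-oxo-4H-pyran-2-yl)-3-[(triisopropylsilyl)oxy]buta-1,3-dien-1-one | O=C=C(CC=C(C)C)/C(O[Si](C(C)C)(C(C)C)C(C)C)=C\c1cc(=O)cco1 | intermediate
11 | 6-(3-methylbut-2-en-1-yl)-7-[(triisopropylsilyl)oxy]-4aH-chromene-4,5-dione | CC(C)=CCC1=C(O[Si](C(C)C)(C(C)C)C(C)C)C=C2OC=CC(=O)C2C1=O | intermediate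
12 | 5-hydroxy-6-(3-methylbut-2-en-1-yl)-7-[(triisopropylsilyl)oxy]-4H-chromen-4-one | CC(C)=CCc1c(O[Si](C(C)C)(C(C)C)C(C)C)cc2occc(=O)c2c1O | intermediate
13 | 4-bromo-2-methoxyphenol | COc1cc(Br)ccc1O | starting material
14 | (4-bromo-2-methoxyphenoxy)triisopropylsilane | COc1cc(Br)ccc1O[Si](C(C)C)(C(C)C)C(C)C | intermediate
15 | {3-methoxy-4-[(triisopropylsilyl)oxy]phenyl}lithium | [Li]c1ccc(O[Si](C(C)C)(C(C)C)C(C)C)c(OC)c1 | intermediate
16 | {3-methoxy-4-[(triisopropylsilyl)oxy]phenyl}boronic acid | COc1cc(B(O)O)ccc1O[Si](C(C)C)(C(C)C)C(C)C | intermediate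
17 | (2S)-5-hydroxy-2-{3-methoxy-4-[(triisopropylsilyl)oxy]phenyl}-6-(3-methylbut-2-en-1-yl)-7-[(triisopropylsilyl)oxy]-2,3-dihydro-4H-chromen-4-one | COc1cc([C@@H]2CC(=O)c3c(cc(O[Si](C(C)C)(C(C)C)C(C)C)c(CC=C(C)C)c3O)O2)ccc1O[Si](C(C)C)(C(C)C)C(C)C | intermediate
18 | (2S)-5,7-dihydroxy-2-(4-hydroxy-3-methoxyphenyl)-6-(3-methylbut-2-en-1-yl)-2,3-dihydro-4H-chromen-4-one | COc1cc([C@@H]2CC(=O)c3c(cc(O)c(CC=C(C)C)c3O)O2)ccc1O | target

**Step count and risk**
Total step count: 7. Longest linear sequence: 4 steps (steps 1, 3, 6, 7).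

Steps most likely to fail:

1. Step 3 (benzannulation). Light-induced decomposition of the pyranone chromophore or carbene side reactions (cyclopropanation of the prenyl alkene, cyclopropenation of the alkyne) could compete with the Wolff rearrangement. The fallback makes the same ketene in the dark and sets out from diazoketone 3. A Wolff rearrangement of 3 in water (cat. AgOCOPh, Et3N, THF/H2O, Arndt–Eistert homologation) would give (4-oxo-4H-pyran-2-yl)acetic acid F1. Thionyl chloride at 0 °C would convert it into (4-oxo-4H-pyran-2-yl)acetyl chloride F2, used at once because F1 may lose CO2 on warming. Slow addition of Et3N to F2 and siloxyalkyne 7 in toluene would release ketene 8 by dehydrochlorination. The route would be rejoined at cyclobutenone 9 and, after heating at 80–110 °C, at chromone 12.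

2. Step 6 (asymmetric 1,4-addition). Insertion of the electron-rich 5-hydroxychromone could be slow, or the chromone could bind rhodium as a chelating keto-phenolate, so that protodeboronation of 16 wins; facial selectivity could also be poor. The fallback is a racemic addition followed by kinetic resolution and sets out from chromone 12 and bromide 14. Magnesium in THF would convert 14 into {3-methoxy-4-[(triisopropylsilyl)oxy]phenyl}magnesium bromide F3. Copper-catalysed conjugate addition of F3 (excess) to 12 (CuBr·SMe2, Me3SiCl, THF, −40 °C, dilute HCl work-up) would give the racemic flavanone rac-5-hydroxy-2-{3-methoxy-4-[(triisopropylsilyl)oxy]phenyl}-6-(3-methylbut-2-en-1-yl)-7-[(triisopropylsilyl)oxy]-2,3-dihydro-4H-chromen-4-one F4. Transfer hydrogenation with RuCl[(R,R)-TsDPEN](p-cymene) in HCO2H/Et3N should reduce the (2R)-enantiomer faster, to the cis-alcohol (2R,4R)-2-{3-methoxy-4-[(triisopropylsilyl)oxy]phenyl}-6-(3-methylbut-2-en-1-yl)-7-[(triisopropylsilyl)oxy]-3,4-dihydro-2H-chromene-4,5-diol F5. The unreacted (2S)-flavanone is 17, where the route is rejoined.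

3. Step 2 (siloxyalkyne). The amide base or LiCHBr2 could deprotonate the doubly activated CH2 (α to the ester and allylic) instead of adding to the ester, and the alkene could migrate into conjugation. The fallback makes the ynolate by oxidation of an acetylide and sets out from ester 4. Reduction with i-Bu2AlH at −78 °C would give 4-methylpent-3-enal F6. A Corey–Fuchs olefination (CBr4, PPh3, CH2Cl2, 0 °C) would give 1,1-dibromo-5-methylhexa-1,4-diene F7. n-BuLi (2 equiv, THF, −78 °C) would convert F7 into (5-methylhex-4-en-1-yn-1-yl)lithium F8. Oxidation of F8 with LiOOt-Bu (from t-BuOOH and LiN(SiMe3)2) would give ynolate 6, and i-Pr3SiOSO2CF3 would silylate it to 7, where the route is rejoined.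

**Further compounds**
F1 | step 3 | (4-oxo-4H-pyran-2-yl)acetic acid | O=C(O)Cc1cc(=O)cco1
F2 | step 3 | (4-oxo-4H-pyran-2-yl)acetyl chloride | O=C(Cl)Cc1cc(=O)cco1
F3 | step 6 | {3-methoxy-4-[(triisopropylsilyl)oxy]phenyl}magnesium bromide | COc1cc([Mg]Br)ccc1O[Si](C(C)C)(C(C)C)C(C)C
F4 | step 6 | rac-5-hydroxy-2-{3-methoxy-4-[(triisopropylsilyl)oxy]phenyl}-6-(3-methylbut-2-en-1-yl)-7-[(triisopropylsilyl)oxy]-2,3-dihydro-4H-chromen-4-one | COc1cc(C2CC(=O)c3c(cc(O[Si](C(C)C)(C(C)C)C(C)C)c(CC=C(C)C)c3O)O2)ccc1O[Si](C(C)C)(C(C)C)C(C)C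
F5 | step 6 | (2R,4R)-2-{3-methoxy-4-[(triisopropylsilyl)oxy]phenyl}-6-(3-methylbut-2-en-1-yl)-7-[(triisopropylsilyl)oxy]-3,4-dihydro-2H-chromene-4,5-diol | COc1cc([C@H]2C[C@@H](O)c3c(cc(O[Si](C(C)C)(C(C)C)C(C)C)c(CC=C(C)C)c3O)O2)ccc1O[Si](C(C)C)(C(C)C)C(C)C
F6 | step 2 | 4-methylpent-3-enal | CC(C)=CCC=O
F7 | step 2 | 1,1-dibromo-5-methylhexa-1,4-diene | BrC(Br)=CCC=C(C)C
F8 | step 2 | (5-methylhex-4-en-1-yn-1-yl)lithium | [Li]C#CCC=C(C)C
A1 | direct plan | 3,5-bis(methoxymethoxy)-4-(3-methylbut-2-en-1-yl)-2-(trimethylsilyl)phenyl trifluoromethanesulfonate | COCOc1cc(OS(=O)(=O)C(F)(F)F)c([Si](C)(C)C)c(OCOC)c1CC=C(C)C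
A2 | direct plan | 1,2-didehydro-3,5-bis(methoxymethoxy)-4-(3-methylbut-2-en-1-yl)benzene | COCOC1=C(CC=C(C)C)C(OCOC)=CC#C1
A3 | direct plan | (3S)-3-hydroxy-3-[3-methoxy-4-(methoxymethoxy)phenyl]propanenitrile | COCOc1ccc([C@@H](O)CC#N)cc1OC
A4 | direct plan | (2S)-5,7-bis(methoxymethoxy)-2-[3-methoxy-4-(methoxymethoxy)phenyl]-6-(3-methylbut-2-en-1-yl)-2,3-dihydro-4H-chromen-4-one | COCOc1ccc([C@@H]2CC(=O)c3c(cc(OCOC)c(CC=C(C)C)c3OCOC)O2)cc1OC
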